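**Plan**

- Retrosynthesis: the C4a,C5-diol goes back to a C4a=C5 olefin. Ring B is opened at C4a=C5 (metathesis), C8–C7 (Grignard addition) and C8a–C8 (allylation). Both C–Br bonds go back to C–O. Ring A is cut at C2–C3, C4–C4a and C1–C2 into a terminal alkyne, an isopropenyl(methoxy)carbene chromium complex and CO.
- Enabling feature: ring A has oxygen at C2 and, para to it, at C4a, and the quaternary C1' of ring C sits on C3 next to the C2 oxygen. A carbene benzannulation lays down exactly this 4-alkoxyphenol around a tert-alkyl acetylene, so the crowded C1'–C3 bond is never made by coupling.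
- Forward order: ring C (from camphanic acid, turned into an alkynol), then ring A (step 6), reduction of ring A to a bis(silyl enol ether), quaternisation of C8a, closure of ring B, then the bromides, the dienone and the diol.
- Stereochemistry: C1' from the chiral pool; C3' by hydride reduction beside the ethynyl group and a late SN2 bromination; C8a by ligand-controlled Pd allylation; C8 by radical hydrogenation of a bromoalkene anti to the C8a methyl; C4a and C5 by epoxidation anti to that methyl and trans-diaxial hydrolysis.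

Key step: step 6

Remark on numbering: ring A = C1, C2, C3, C4, C4a, C8a; ring B = C4a, C5, C6, C7, C8, C8a; ring C = C1' to C5' (C1' quaternary, C3' brominated). TBS = tert-butyldimethylsilyl, TMS = trimethylsilyl, RC = (1S,3S)-3-(TBS-oxy)-1,2,2-trimethylcyclopentyl.

Assumption: the (1R,4S) antipode of camphanic acid is taken as a catalogue compound, and the Pd allylation of step 10 is taken to follow the facial sense known for 2-methylcyclohexanone enolates (hence the (R) ligand).

**Route**

Step 1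
Reactants: 1 (1R,4S)-camphanic acid
Product: 3 (3S)-3-(hydroxymethyl)-2,2,3-trimethylcyclopentan-1-one, via triol 2 (not isolated)
Conditions: LiAlH4, THF, reflux; then NaIO4, THF/H2O, 0 to 23 °C
Reagents that add atoms: none
Why: LiAlH4 reduces the lactone and the acid to a triol whose tertiary/primary 1,2-diol is then cut by periodate (glycol cleavage), which removes the former carboxyl carbon as formaldehyde and leaves the C3' ketone next to the untouched quaternary C1'.

Step 2
Reactants: 3 (3S)-3-(hydroxymethyl)-2,2,3-trimethylcyclopentan-1-one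
Product: 4 (1S)-1,2,2-trimethyl-3-oxocyclopentane-1-carbaldehyde
Conditions: Dess–Martin periodinane, NaHCO3, CH2Cl2, 23 °C
Reagents that add atoms: none
Why: Dess–Martin oxidation of the neopentyl primary alcohol should stop cleanly at the aldehyde, which has no α-hydrogen and so cannot epimerise or enolise.

Step 3
Reactants: 4 (1S)-1,2,2-trimethyl-3-oxocyclopentane-1-carbaldehyde
Product: 5 (3R)-3-ethynyl-2,2,3-trimethylcyclopentan-1-one
Conditions: dimethyl (1-diazo-2-oxopropyl)phosphonate, K2CO3, MeOH, 0 to 23 °C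
Reagents that add atoms: dimethyl (1-diazo-2-oxopropyl)phosphonate, COP(=O)(OC)C(=[N+]=[N-])C(C)=O
Why: Ohira–Bestmann (Seyferth–Gilbert) homologation turns the aldehyde into the terminal alkyne, the ketone between the gem-dimethyl carbon and a methylene being too hindered to react with the diazophosphonate anion.

Step 4
Reactants: 5 (3R)-3-ethynyl-2,2,3-trimethylcyclopentan-1-one
Product: 6 (1S,3R)-3-ethynyl-2,2,3-trimethylcyclopentan-1-ol
Conditions: LiBH(s-Bu)3, THF, −78 °C; aq. NH4Cl
Reagents that add atoms: none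
Why: Ketone reduction with a bulky trialkylborohydride should deliver hydride to the face of the cyclopentanone that carries the thin ethynyl rod rather than the C1' methyl group, which puts the new C3' hydroxyl cis to that methyl and trans to the alkyne (1S), the arrangement needed for inversion in step 22.

Step 5
Reactants: 7 2-bromopropene; 8 chromium hexacarbonyl
Product: 11 pentacarbonyl[methoxy(prop-1-en-2-yl)carbene]chromium, via isopropenyllithium 9 (not isolated), via lithium acylchromate 10 (not isolated)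
Conditions: t-BuLi (2 equiv), Et2O, −78 °C; Cr(CO)6, 0 to 23 °C; Me3OBF4, CH2Cl2, 0 °C
Reagents that add atoms: trimethyloxonium tetrafluoroborate, C[O+](C)C.F[B-](F)(F)F
Why: Fischer carbene synthesis: bromine–lithium exchange gives isopropenyllithium, which adds to a CO ligand of Cr(CO)6, and O-methylation of the acylmetalate by the oxonium salt gives the alkenyl(methoxy)carbene complex.

Step 6
Reactants: 6 (1S,3R)-3-ethynyl-2,2,3-trimethylcyclopentan-1-ol; 11 pentacarbonyl[methoxy(prop-1-en-2-yl)carbene]chromium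
Product: 13 2-[(1S,3S)-3-hydroxy-1,2,2-trimethylcyclopentyl]-4-methoxy-5-methylphenol, via tricarbonylchromium arene complex 12 (not isolated)
Conditions: THF, 55 °C; then air, MeCN, 23 °C
Reagents that add atoms: none
Why: Thermal loss of CO from 11 opens a site for the alkyne, which inserts with its tert-alkyl-bearing carbon remote from the carbene carbon; CO insertion then gives a chromium-bound dienylketene, and 6π-electrocyclisation followed by enolisation gives the tricarbonylchromium complex of the phenol, which air sets free. The closest known reaction type is the Dötz benzannulation of alkenyl(alkoxy)carbene chromium complexes with terminal alkynes, tert-alkyl acetylenes included. Ring A is the only ring closed, and it closes by 6π-electrocyclisation of the dienylketene, C1–C2 being the last bond after C4–C4a and C2–C3. No stereocentre is created, and C1' and C3' are spectators because C1' is quaternary and the medium is neutral. The one selectivity required is regiochemical: the substituted alkyne carbon must become C3 next to the CO-derived C2, which the size difference between the quaternary C1' group and hydrogen secures, while the C3' hydroxyl, trans to the alkyne on the five-membered ring, cannot reach the ketene.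

Step 7
Reactants: 13 2-[(1S,3S)-3-hydroxy-1,2,2-trimethylcyclopentyl]-4-methoxy-5-methylphenol
Product: 14 2-[(1S,3S)-3-hydroxy-1,2,2-trimethylcyclopentyl]-5-methylcyclohexa-2,5-diene-1,4-dione
Conditions: PhI(OAc)2, MeCN/H2O, 0 °C
Reagents that add atoms: water, O
Why: Oxidative demethylation of a para-methoxyphenol by the diacetoxyiodoarene in aqueous acetonitrile gives the para-quinone by way of a hemiketal, and the hindered secondary alcohol is not touched by this oxidant.

Step 8
Reactants: 14 2-[(1S,3S)-3-hydroxy-1,2,2-trimethylcyclopentyl]-5-methylcyclohexa-2,5-diene-1,4-dione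
Product: 16 1,4-bis(TBS-oxy)-2-methyl-5-RC-benzene, via hydroquinone 15 (not isolated)
Conditions: Na2S2O4, THF/H2O, 23 °C; then TBSOTf, 2,6-lutidine, CH2Cl2, 0 to 23 °C
Reagents that add atoms: tert-butyldimethylsilyl trifluoromethanesulfonate, CC(C)(C)[Si](C)(C)OS(=O)(=O)C(F)(F)F
Why: Dithionite reduction gives the air-sensitive hydroquinone, which is silylated at once together with the C3' alcohol (silyl ether formation with a silyl triflate, needed for the phenol beside the quaternary C1'), so that both ring A oxygens carry the same silyl group.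

Step 9
Reactants: 16 1,4-bis(TBS-oxy)-2-methyl-5-RC-benzene
Product: 17 1,4-bis(TBS-oxy)-2-methyl-5-RC-cyclohexa-1,4-diene
Conditions: Li, NH3 (l), THF, t-BuOH, −78 to −33 °C
Reagents that add atoms: none
Why: Birch reduction of the 1,4-bis(silyloxy)arene should protonate the two unsubstituted positions C1 and C4, which keeps both oxygenated and both alkylated carbons olefinic and gives a bis(silyl enol ether) whose C4a=C8a enol ether is regiodefined, while the alkyl silyl ether is inert to lithium in ammonia.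

Step 10
Reactants: 17 1,4-bis(TBS-oxy)-2-methyl-5-RC-cyclohexa-1,4-diene
Product: 18 (2S)-2-allyl-2-methyl-4-(TBS-oxy)-5-RC-cyclohex-4-en-1-one
Conditions: Pd2(dba)3 (2.5 mol %), (R)-t-Bu-PHOX (6 mol %), diallyl carbonate, Bu4N[Ph3SiF2] (35 mol %), THF, 25 to 40 °C
Reagents that add atoms: diallyl carbonate, C=CCOC(=O)OCC=C
Why: Asymmetric Tsuji allylation of a silyl enol ether: fluoride and allyl oxide should unmask only the exposed C4a enolate (the C2 enol ether is screened by the quaternary C1'), and inner-sphere allylation of the Pd enolate under the (R)-phosphinooxazoline ligand forms the quaternary C8a in the (S) configuration without enolate equilibration toward C4, as established for 2-methylcyclohexanone enolates.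

Step 11
Reactants: 18 (2S)-2-allyl-2-methyl-4-(TBS-oxy)-5-RC-cyclohex-4-en-1-one
Product: 19 (2R)-2-methyl-2-[(E)-prop-1-enyl]-4-(TBS-oxy)-5-RC-cyclohex-4-en-1-one
Conditions: RuHCl(CO)(PPh3)3 (5 mol %), toluene, 80 °C
Reagents that add atoms: none
Why: Ruthenium hydride-catalysed olefin migration (allyl to propenyl isomerisation) moves the double bond by one position only, because the next carbon, C8a, is quaternary, and the E isomer is favoured.

Step 12
Reactants: 19 (2R)-2-methyl-2-[(E)-prop-1-enyl]-4-(TBS-oxy)-5-RC-cyclohex-4-en-1-one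
Product: 20 (1R)-1-methyl-2-oxo-5-(TBS-oxy)-4-RC-cyclohex-4-ene-1-carbaldehyde
Conditions: OsO4 (2 mol %), NaIO4, 2,6-lutidine, dioxane/H2O, 23 °C
Reagents that add atoms: sodium periodate (source of the aldehyde oxygen by way of OsO4), [Na+].[O-]I(=O)(=O)=O
Why: Lemieux–Johnson cleavage (osmylation, then periodate scission of the glycol) should take the disubstituted propenyl group in preference to the tetrasubstituted enol ether screened by C1', leaving the C8 aldehyde on a carbon that cannot epimerise.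

Step 13
Reactants: 20 (1R)-1-methyl-2-oxo-5-(TBS-oxy)-4-RC-cyclohex-4-ene-1-carbaldehyde; 21 4-bromo-2-methylbut-1-ene
Product: 24 (2R)-2-methyl-2-[4-methyl-1-(TMS-oxy)pent-4-enyl]-4-(TBS-oxy)-5-RC-cyclohex-4-en-1-one (C8 epimers), via Grignard reagent 22 (not isolated), via magnesium alkoxide 23 (not isolated)
Conditions: 21, Mg, THF, 23 °C; then 20, THF, −78 °C; then TMSOTf, 2,6-lutidine, −78 to 0 °C
Reagents that add atoms: trimethylsilyl trifluoromethanesulfonate, C[Si](C)(C)OS(=O)(=O)C(F)(F)F
Why: Grignard addition at −78 °C should select the aldehyde over the C4a ketone, which is flanked by the quaternary C8a, and the magnesium alkoxide is silylated in the same flask; C8 is formed as a mixture of epimers, which is of no consequence because it is oxidised in step 16.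

Step 14
Reactants: 24 (2R)-2-methyl-2-[4-methyl-1-(TMS-oxy)pent-4-enyl]-4-(TBS-oxy)-5-RC-cyclohex-4-en-1-one
Product: 25 1-methylidene analogue of 24 (C4a=CH2 in place of C4a=O; C8 epimers)
Conditions: Cp2TiMe2, toluene, 70 °C
Reagents that add atoms: dimethyltitanocene, C[Ti](C)(C1C=CC=C1)C1C=CC=C1
Why: Petasis methylenation with the titanocene methylidene, a non-basic reagent, should olefinate the hindered and enolisable C4a ketone without retro-aldol cleavage and without touching the silyl ethers.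

Step 15
Reactants: 25 1-methylidene analogue of 24
Product: 26 (8aS)-5,8a-dimethyl-2-(TBS-oxy)-8-(TMS-oxy)-3-RC-1,4,6,7,8,8a-hexahydronaphthalene (C8 epimers)
Conditions: second-generation Hoveyda–Grubbs catalyst (10 mol %), toluene, 100 °C
Reagents that add atoms: none
Why: Ring-closing metathesis of the two 1,1-disubstituted olefins closes ring B as a six-membered ring with the tetrasubstituted C4a=C5 double bond and loss of ethene, the enol ether and the silyl ethers being inert to the ruthenium carbene.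

Step 16
Reactants: 26 (8aS)-5,8a-dimethyl-2-(TBS-oxy)-8-(TMS-oxy)-3-RC-1,4,6,7,8,8a-hexahydronaphthalene
Product: 28 (8aS)-5,8a-dimethyl-2-(TBS-oxy)-3-RC-1,4,6,7-tetrahydronaphthalen-8(8aH)-one (target numbering), via alcohol 27 (not isolated)
Conditions: K2CO3 (cat.), MeOH, 0 °C; then Dess–Martin periodinane, NaHCO3, CH2Cl2, 23 °C
Reagents that add atoms: none
Why: Carbonate-catalysed methanolysis removes only the trimethylsilyl ether, and Dess–Martin oxidation of the freed secondary alcohol gives the C8 ketone, which erases the undefined C8 centre.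

Step 17
Reactants: 28 (8aS)-5,8a-dimethyl-2-(TBS-oxy)-3-RC-1,4,6,7-tetrahydronaphthalen-8(8aH)-one
Product: 29 (8aS)-5,8a-dimethyl-2-(TBS-oxy)-3-RC-1,4,6,8a-tetrahydronaphthalen-8-yl trifluoromethanesulfonate
Conditions: KN(SiMe3)2, PhNTf2, THF, −78 to 0 °C
Reagents that add atoms: N-phenylbis(trifluoromethanesulfonimide), O=S(=O)(N(c1ccccc1)S(=O)(=O)C(F)(F)F)C(F)(F)F
Why: Enol triflate formation: the C8 ketone has α-hydrogens only at C7, so deprotonation by the silylamide and O-sulfonylation by the triflimide give the C7=C8 enol triflate as the sole regioisomer.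

Step 18
Reactants: 29 (8aS)-5,8a-dimethyl-2-(TBS-oxy)-3-RC-1,4,6,8a-tetrahydronaphthalen-8-yl trifluoromethanesulfonate
Product: 30 (8aS)-8-bromo-5,8a-dimethyl-2-(TBS-oxy)-3-RC-1,4,6,8a-tetrahydronaphthalene
Conditions: Ni(cod)2 (10 mol %), LiBr, DMA/THF, 23 °C
Reagents that add atoms: lithium bromide, [Li+].[Br-]
Why: Nickel-catalysed halide exchange of an alkenyl triflate (oxidative addition, triflate-for-bromide exchange, reductive elimination) should give the bromoalkene under neutral conditions that spare the silyl ethers.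

Step 19
Reactants: 30 (8aS)-8-bromo-5,8a-dimethyl-2-(TBS-oxy)-3-RC-1,4,6,8a-tetrahydronaphthalene
Product: 31 (8S,8aS)-8-bromo-5,8a-dimethyl-2-(TBS-oxy)-3-RC-1,4,6,7,8,8a-hexahydronaphthalene
Conditions: Mn(dpm)3 (10 mol %), PhSiH3, t-BuOOH, i-PrOH, 23 °C
Reagents that add atoms: none
Why: Hydrogen-atom-transfer hydrogenation with a manganese hydride, a method that reduces haloalkenes without loss of halogen: hydrogen should add first to C7, the less hindered end of the only trisubstituted olefin, and the C8 α-bromo radical then takes hydrogen on the face opposite the axial C8a methyl, so bromine ends equatorial and cis to that methyl (8S).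

Step 20
Reactants: 31 (8S,8aS)-8-bromo-5,8a-dimethyl-2-(TBS-oxy)-3-RC-1,4,6,7,8,8a-hexahydronaphthalene
Product: 32 (8S,8aS)-8-bromo-5,8a-dimethyl-3-RC-6,7,8,8a-tetrahydronaphthalen-2(1H)-one
Conditions: DDQ, 2,6-lutidine, CH2Cl2/H2O, 0 to 23 °C
Reagents that add atoms: none
Why: DDQ dehydrogenation of a silyl enol ether: hydride abstraction from the doubly allylic C4 gives a silyloxy-stabilised pentadienyl cation, and loss of the silyl group to water gives the linearly conjugated C3=C4/C4a=C5 dienone, C8a being quaternary so that no aromatisation can follow.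

Step 21
Reactants: 32 (8S,8aS)-8-bromo-5,8a-dimethyl-3-RC-6,7,8,8a-tetrahydronaphthalen-2(1H)-one
Product: 33 (8S,8aS)-8-bromo-3-[(1S,3S)-3-hydroxy-1,2,2-trimethylcyclopentyl]-5,8a-dimethyl-6,7,8,8a-tetrahydronaphthalen-2(1H)-one
Conditions: HF·pyridine, pyridine, THF, 0 to 23 °C
Reagents that add atoms: none
Why: Desilylation with buffered HF·pyridine frees the C3' alcohol without affecting the secondary bromide or the dienone.

Step 22
Reactants: 33 (8S,8aS)-8-bromo-3-[(1S,3S)-3-hydroxy-1,2,2-trimethylcyclopentyl]-5,8a-dimethyl-6,7,8,8a-tetrahydronaphthalen-2(1H)-one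
Product: 34 (8S,8aS)-8-bromo-3-[(1R,3R)-3-bromo-1,2,2-trimethylcyclopentyl]-5,8a-dimethyl-6,7,8,8a-tetrahydronaphthalen-2(1H)-one
Conditions: CBr4, PPh3, CH2Cl2, 0 to 40 °C
Reagents that add atoms: tetrabromomethane, BrC(Br)(Br)Br
Why: Appel reaction: bromide displaces the oxyphosphonium group with inversion (SN2 at a cyclopentyl carbon next to a quaternary centre, as is known for steroidal 17-alcohols), which turns the C3' alcohol trans to ring A into the bromide cis to ring A (3'R).

Step 23
Reactants: 34 (8S,8aS)-8-bromo-3-[(1R,3R)-3-bromo-1,2,2-trimethylcyclopentyl]-5,8a-dimethyl-6,7,8,8a-tetrahydronaphthalen-2(1H)-one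
Product: 35 (4aR,5S,8S,8aS)-4a,5-epoxide of 34 (oxygen anti to the C8a methyl)
Conditions: mCPBA, NaHCO3, CH2Cl2, 0 °C
Reagents that add atoms: 3-chloroperbenzoic acid, OOC(=O)c1cccc(Cl)c1
Why: Peracid (Prilezhaev) epoxidation should take the electron-rich tetrasubstituted γ,δ-olefin of the dienone rather than the α,β-olefin and should come from the face opposite the axial C8a methyl group, as with Δ5-steroids.

Step 24
Reactants: 35 (4aR,5S,8S,8aS)-4a,5-epoxide of 34
Product: 36 (4aR,5R,8S,8aS)-8-bromo-3-[(1R,3R)-3-bromo-1,2,2-trimethylcyclopentyl]-4a,5-dihydroxy-5,8a-dimethyl-4a,5,6,7,8,8a-hexahydronaphthalen-2(1H)-one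
Conditions: HClO4 (aq., 0.5 M), THF, 0 to 23 °C
Reagents that add atoms: water, O
Why: Acid-catalysed epoxide hydrolysis with trans-diaxial opening (Fürst–Plattner rule): water should attack the tertiary C5, not C4a whose cationic character is disfavoured by the adjoining enone, with inversion from the face of the C8a methyl, which gives the C4a hydroxyl anti and the C5 hydroxyl syn to that methyl (4aR,5R).

**Compound list**

1 | (1R,4S)-camphanic acid [(1R,4S)-4,7,7-trimethyl-3-oxo-2-oxabicyclo[2.2.1]heptane-1-carboxylic acid] | CC1(C)[C@](C(=O)O)(O2)CC[C@]1(C)C2=O | starting material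
2 | (1R,3S)-1,3-bis(hydroxymethyl)-2,2,3-trimethylcyclopentan-1-ol | CC1(C)[C@](CO)(O)CC[C@]1(C)CO | intermediate
3 | (3S)-3-(hydroxymethyl)-2,2,3-trimethylcyclopentan-1-one | CC1(C)C(=O)CC[C@]1(C)CO | intermediate
4 | (1S)-1,2,2-trimethyl-3-oxocyclopentane-1-carbaldehyde | CC1(C)C(=O)CC[C@]1(C)C=O | intermediate
5 | (3R)-3-ethynyl-2,2,3-trimethylcyclopentan-1-one | CC1(C)C(=O)CC[C@]1(C)C#C | intermediate
6 | (1S,3R)-3-ethynyl-2,2,3-trimethylcyclopentan-1-ol (hydroxyl trans to ethynyl) | CC1(C)[C@@H](O)CC[C@]1(C)C#C | intermediate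
7 | 2-bromopropene | CC(Br)=C | starting material
8 | chromium hexacarbonyl | O=C=[Cr](=C=O)(=C=O)(=C=O)(=C=O)=C=O | starting material
9 | isopropenyllithium | [Li]C(C)=C | intermediate
10 | lithium pentacarbonyl(2-methylprop-2-enoyl)chromate | [Li]OC(=[Cr](=C=O)(=C=O)(=C=O)(=C=O)=C=O)C(C)=C | intermediate
11 | pentacarbonyl[methoxy(prop-1-en-2-yl)carbene]chromium | COC(=[Cr](=C=O)(=C=O)(=C=O)(=C=O)=C=O)C(C)=C | intermediate
12 | tricarbonylchromium η6-arene complex of phenol 13 (written as two parts) | CC1(C)[C@@H](O)CC[C@]1(C)c2cc(OC)c(C)cc2O.O=C=[Cr](=C=O)=C=O | intermediate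
13 | 2-[(1S,3S)-3-hydroxy-1,2,2-trimethylcyclopentyl]-4-methoxy-5-methylphenol | CC1(C)[C@@H](O)CC[C@]1(C)c2cc(OC)c(C)cc2O | intermediate
14 | 2-[(1S,3S)-3-hydroxy-1,2,2-trimethylcyclopentyl]-5-methylcyclohexa-2,5-diene-1,4-dione | CC1(C)[C@@H](O)CC[C@]1(C)C2=CC(=O)C(C)=CC2=O | intermediate
15 | 2-[(1S,3S)-3-hydroxy-1,2,2-trimethylcyclopentyl]-5-methylbenzene-1,4-diol | CC1(C)[C@@H](O)CC[C@]1(C)c2cc(O)c(C)cc2O | intermediate
16 | 1,4-bis(TBS-oxy)-2-methyl-5-[(1S,3S)-3-(TBS-oxy)-1,2,2-trimethylcyclopentyl]benzene | CC1(C)[C@@H](O[Si](C)(C)C(C)(C)C)CC[C@]1(C)c2cc(O[Si](C)(C)C(C)(C)C)c(C)cc2O[Si](C)(C)C(C)(C)C | intermediate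
17 | 1,4-bis(TBS-oxy)-2-methyl-5-[(1S,3S)-3-(TBS-oxy)-1,2,2-trimethylcyclopentyl]cyclohexa-1,4-diene | CC1(C)[C@@H](O[Si](C)(C)C(C)(C)C)CC[C@]1(C)C2=C(O[Si](C)(C)C(C)(C)C)CC(C)=C(O[Si](C)(C)C(C)(C)C)C2 | intermediate
18 | (2S)-2-allyl-2-methyl-4-(TBS-oxy)-5-RC-cyclohex-4-en-1-one | CC1(C)[C@@H](O[Si](C)(C)C(C)(C)C)CC[C@]1(C)C2=C(O[Si](C)(C)C(C)(C)C)C[C@](C)(CC=C)C(=O)C2 | intermediate
19 | (2R)-2-methyl-2-[(E)-prop-1-enyl]-4-(TBS-oxy)-5-RC-cyclohex-4-en-1-one | CC1(C)[C@@H](O[Si](C)(C)C(C)(C)C)CC[C@]1(C)C2=C(O[Si](C)(C)C(C)(C)C)C[C@](C)(/C=C/C)C(=O)C2 | intermediate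
20 | (1R)-1-methyl-2-oxo-5-(TBS-oxy)-4-RC-cyclohex-4-ene-1-carbaldehyde | CC1(C)[C@@H](O[Si](C)(C)C(C)(C)C)CC[C@]1(C)C2=C(O[Si](C)(C)C(C)(C)C)C[C@](C)(C=O)C(=O)C2 | intermediate
21 | 4-bromo-2-methylbut-1-ene | CC(=C)CCBr | starting material
22 | (3-methylbut-3-enyl)magnesium bromide | CC(=C)CC[Mg]Br | intermediate
23 | bromomagnesium alkoxide of the C8 carbinol (C8 epimers) | CC1(C)[C@@H](O[Si](C)(C)C(C)(C)C)CC[C@]1(C)C2=C(O[Si](C)(C)C(C)(C)C)C[C@](C)(C(O[Mg]Br)CCC(C)=C)C(=O)C2 | intermediate
24 | (2R)-2-methyl-2-[4-methyl-1-(TMS-oxy)pent-4-enyl]-4-(TBS-oxy)-5-RC-cyclohex-4-en-1-one (C8 epimers) | CC1(C)[C@@H](O[Si](C)(C)C(C)(C)C)CC[C@]1(C)C2=C(O[Si](C)(C)C(C)(C)C)C[C@](C)(C(O[Si](C)(C)C)CCC(C)=C)C(=O)C2 | intermediate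
25 | 1-methylidene analogue of 24 (C4a=CH2; C8 epimers) | CC1(C)[C@@H](O[Si](C)(C)C(C)(C)C)CC[C@]1(C)C2=C(O[Si](C)(C)C(C)(C)C)C[C@](C)(C(O[Si](C)(C)C)CCC(C)=C)C(=C)C2 | intermediate
26 | (8aS)-5,8a-dimethyl-2-(TBS-oxy)-8-(TMS-oxy)-3-RC-1,4,6,7,8,8a-hexahydronaphthalene (C8 epimers) | CC1(C)[C@@H](O[Si](C)(C)C(C)(C)C)CC[C@]1(C)C3=C(O[Si](C)(C)C(C)(C)C)C[C@]2(C)C(O[Si](C)(C)C)CCC(C)=C2C3 | intermediate
27 | (8aS)-5,8a-dimethyl-2-(TBS-oxy)-3-RC-1,4,6,7,8,8a-hexahydronaphthalen-8-ol (target numbering; C8 epimers) | CC1(C)[C@@H](O[Si](C)(C)C(C)(C)C)CC[C@]1(C)C3=C(O[Si](C)(C)C(C)(C)C)C[C@]2(C)C(O)CCC(C)=C2C3 | intermediate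
28 | (8aS)-5,8a-dimethyl-2-(TBS-oxy)-3-RC-1,4,6,7-tetrahydronaphthalen-8(8aH)-one (target numbering) | CC1(C)[C@@H](O[Si](C)(C)C(C)(C)C)CC[C@]1(C)C3=C(O[Si](C)(C)C(C)(C)C)C[C@]2(C)C(=O)CCC(C)=C2C3 | intermediate
29 | C7=C8 enol triflate of 28 | CC1(C)[C@@H](O[Si](C)(C)C(C)(C)C)CC[C@]1(C)C3=C(O[Si](C)(C)C(C)(C)C)C[C@]2(C)C(OS(=O)(=O)C(F)(F)F)=CCC(C)=C2C3 | intermediate
30 | (8aS)-8-bromo-5,8a-dimethyl-2-(TBS-oxy)-3-RC-1,4,6,8a-tetrahydronaphthalene | CC1(C)[C@@H](O[Si](C)(C)C(C)(C)C)CC[C@]1(C)C3=C(O[Si](C)(C)C(C)(C)C)C[C@]2(C)C(Br)=CCC(C)=C2C3 | intermediate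
31 | (8S,8aS)-8-bromo-5,8a-dimethyl-2-(TBS-oxy)-3-RC-1,4,6,7,8,8a-hexahydronaphthalene | CC1(C)[C@@H](O[Si](C)(C)C(C)(C)C)CC[C@]1(C)C3=C(O[Si](C)(C)C(C)(C)C)C[C@]2(C)[C@@H](Br)CCC(C)=C2C3 | intermediate
32 | (8S,8aS)-8-bromo-5,8a-dimethyl-3-RC-6,7,8,8a-tetrahydronaphthalen-2(1H)-one | CC1(C)[C@@H](O[Si](C)(C)C(C)(C)C)CC[C@]1(C)C3=CC2=C(C)CC[C@H](Br)[C@@]2(C)CC3=O | intermediate
33 | (8S,8aS)-8-bromo-3-[(1S,3S)-3-hydroxy-1,2,2-trimethylcyclopentyl]-5,8a-dimethyl-6,7,8,8a-tetrahydronaphthalen-2(1H)-one | CC1(C)[C@@H](O)CC[C@]1(C)C3=CC2=C(C)CC[C@H](Br)[C@@]2(C)CC3=O | intermediate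
34 | (8S,8aS)-8-bromo-3-[(1R,3R)-3-bromo-1,2,2-trimethylcyclopentyl]-5,8a-dimethyl-6,7,8,8a-tetrahydronaphthalen-2(1H)-one | CC1(C)[C@H](Br)CC[C@]1(C)C3=CC2=C(C)CC[C@H](Br)[C@@]2(C)CC3=O | intermediate
35 | (4aR,5S,8S,8aS)-4a,5-epoxide of 34 | CC1(C)[C@H](Br)CC[C@]1(C)C3=C[C@]2(O4)[C@]4(C)CC[C@H](Br)[C@@]2(C)CC3=O | intermediate
36 | (4aR,5R,8S,8aS)-8-bromo-3-[(1R,3R)-3-bromo-1,2,2-trimethylcyclopentyl]-4a,5-dihydroxy-5,8a-dimethyl-4a,5,6,7,8,8a-hexahydronaphthalen-2(1H)-one | CC1(C)[C@H](Br)CC[C@]1(C)C1=C[C@]2(O)[C@](C)(O)CC[C@H](Br)[C@@]2(C)CC1=O | target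

**Step count and risks**

Total: 24 steps. Longest linear sequence: 23 steps (steps 1–4 and 6–24, from 1); the carbene complex 11 is a one-step side branch (step 5).

Steps most likely to fail:

1. Step 22 (Appel bromination at C3'). Displacement at a carbon flanked by the gem-dimethyl centre is slow, so ionisation with methyl migration or elimination may outrun substitution. Fallback: setting out from 33, the alcohol is converted into the imidazole-1-sulfonate F1 (1,1'-sulfonyldiimidazole, NaH, THF) and this is displaced with Bu4NBr in toluene at 80 °C. An isolated sulfonate and a free bromide ion replace the oxyphosphonium pathway, inversion is again expected, and the sequence comes back to the route at 34.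

2. Step 19 (radical hydrogenation of the bromoalkene). Hydrogen-atom transfer to the tetrasubstituted C4a=C5 olefin or to the enol ether may compete with transfer to the bromoalkene, or bromine may be lost reductively. Fallback: setting out from ketone 28, condensation with N2H4·H2O (EtOH, 80 °C) gives the hydrazone F2, and CuBr2/LiOt-Bu (THF) converts it into the geminal 8,8-dibromide F3. One bromine is then removed with Bu3SnH (1 equiv) and Et3B/air in toluene at low temperature. The same C8 α-bromo radical arises without a reagent that attacks olefins, it should take hydrogen anti to the C8a methyl, and the sequence comes back at 31.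

3. Step 15 (ring-closing metathesis to the tetrasubstituted olefin). The ruthenium alkylidene may fail to load onto either gem-disubstituted olefin beside the quaternary C8a, leaving the diene unchanged or causing olefin migration. Fallback: setting out from 24, Lemieux–Johnson cleavage of the chain isopropenyl group (OsO4 cat., NaIO4, 2,6-lutidine) gives the methyl ketone F4. Intramolecular McMurry coupling of its C4a and C5 carbonyls (TiCl3(DME)1.5, Zn–Cu, DME, reflux) should then form the C4a=C5 olefin directly, coming back at 26.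

Further compounds
F1 | step 22 | imidazole-1-sulfonate of alcohol 33 | CC1(C)[C@@H](OS(=O)(=O)n4ccnc4)CC[C@]1(C)C3=CC2=C(C)CC[C@H](Br)[C@@]2(C)CC3=O
F2 | step 19 | hydrazone of ketone 28 | CC1(C)[C@@H](O[Si](C)(C)C(C)(C)C)CC[C@]1(C)C3=C(O[Si](C)(C)C(C)(C)C)C[C@]2(C)C(=NN)CCC(C)=C2C3
F3 | step 19 | (8aS)-8,8-dibromo-5,8a-dimethyl-2-(TBS-oxy)-3-RC-1,4,6,7,8,8a-hexahydronaphthalene | CC1(C)[C@@H](O[Si](C)(C)C(C)(C)C)CC[C@]1(C)C3=C(O[Si](C)(C)C(C)(C)C)C[C@]2(C)C(Br)(Br)CCC(C)=C2C3
F4 | step 15 | (2R)-2-methyl-2-[4-oxo-1-(TMS-oxy)pentyl]-4-(TBS-oxy)-5-RC-cyclohex-4-en-1-one (C8 epimers) | CC1(C)[C@@H](O[Si](C)(C)C(C)(C)C)CC[C@]1(C)C2=C(O[Si](C)(C)C(C)(C)C)C[C@](C)(C(O[Si](C)(C)C)CCC(C)=O)C(=O)C2
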